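**Plan**
- Cuts: (i) the bond from the quaternary carbinol carbon C1 to chain carbon C1', opened to two carboxylic acids (a ring acid with its carboxyl on C1 and (13Z)-17-phenylheptadec-13-enoic acid), each used as its N-acyloxyphthalimide; (ii) C11'–C12' of the chain (acetylide alkylation); (iii) the ring is traced to (−)-quinic acid.
- Enabling feature: C1 is the α-carbon of an α-hydroxy acid (C1 of quinic acid) and its oxygen is cis-1,3 to the C5 oxygen across ring CH2-6, so one silicon atom can tie O1 to O5 in a 2,4-dioxa-3-silabicyclo[3.3.1]non-6-ene that puts the carboxyl on a bridgehead.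
- Forward order, ring (taken from the pool, none is built): quinic acid → 1,5-lactone → C3=C4 alkene (Corey–Winter) → allyl ester → inversion at C5 → silylene cage → acid → redox-active ester.
- Forward order, chain and union: 5-phenylpent-1-yne + 12-bromododecanoic acid → ynoic acid → Z-enoic acid → redox-active ester; a nickel-electrocatalytic doubly decarboxylative coupling joins C1 to C1'; fluoride then removes the silicon bridge.
- Stereochemistry: C1 from C1 of quinic acid (retention enforced by the cage at the radical stage), C5 from C5 of quinic acid after Mitsunobu inversion, the Z alkene from syn semi-hydrogenation of the alkyne.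

Key step: step 13

Remark on the chemistry: commercial (−)-quinic acid is taken as the (1S,3R,4S,5R) acid. Ring atoms carry the target numbering throughout (C1 quaternary carbinol, C3=C4, C5 secondary carbinol; these are C1, C3=C4 and C5 of quinic acid). Chain atoms are primed from C1' at the ring.

**Route**

Step 1
Reactants: 1 (−)-quinic acid
Product: 2 quinide, (1S,3R,4R,5R)-1,3,4-trihydroxy-6-oxabicyclo[3.2.1]octan-7-one
Conditions: TsOH·H2O (cat.), toluene/DMF, reflux, Dean–Stark
Reagents that add atoms: none
Why: Acid-catalysed intramolecular Fischer esterification with azeotropic water removal closes the γ-lactone onto C5–OH, the only hydroxyl cis to the carboxyl, which sets C5–OH apart from the cis C3/C4 diol without touching a stereocentre.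

Step 2
Reactants: 2 quinide
Product: 3 3,4-O-thiocarbonylquinide (cis-fused cyclic thionocarbonate of the C3/C4 diol, C1–OH free)
Conditions: 1,1'-thiocarbonyldiimidazole (1.1 equiv), THF/MeCN, 60 °C
Reagents that add atoms: 1,1'-thiocarbonyldiimidazole, S=C(n1ccnc1)n1ccnc1
Why: Thiocarbonyl transfer to the cis-vicinal C3/C4 diol forms the cis-fused cyclic thionocarbonate (first stage of a Corey–Winter olefination), the tertiary C1–OH being too hindered to compete.

Step 3
Reactants: 3 3,4-O-thiocarbonylquinide
Product: 4 (1S,5R)-1-hydroxy-6-oxabicyclo[3.2.1]oct-3-en-7-one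
Conditions: P(OMe)3, 110 °C
Reagents that add atoms: none
Why: Corey–Winter olefination, in which the phosphite takes up sulfur and the resulting 1,3-dioxolan-2-ylidene loses CO2 in a syn cycloreversion, turns the two diol carbons into the C3=C4 double bond and removes two unwanted stereocentres.

Step 4
Reactants: 4 (1S,5R)-1-hydroxy-6-oxabicyclo[3.2.1]oct-3-en-7-one
Product: 5 prop-2-en-1-yl (1S,5R)-1,5-dihydroxycyclohex-3-ene-1-carboxylate (trans-diol)
Conditions: allyl alcohol (solvent), K2CO3 (0.1 equiv), 0 °C to rt; AcOH quench
Reagents that add atoms: prop-2-en-1-ol (allyl alcohol), C=CCO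
Why: Carbonate-catalysed alcoholysis (transesterification) of the strained bridged lactone in neat allyl alcohol opens it by acyl–oxygen cleavage to the allyl ester, freeing the allylic C5–OH with both stereocentres unchanged.

Step 5
Reactants: 5 prop-2-en-1-yl (1S,5R)-1,5-dihydroxycyclohex-3-ene-1-carboxylate
Product: 6 prop-2-en-1-yl (1S,5S)-1-hydroxy-5-[(4-nitrobenzoyl)oxy]cyclohex-3-ene-1-carboxylate
Conditions: 4-nitrobenzoic acid, PPh3, DIAD, THF, 0 °C to rt
Reagents that add atoms: 4-nitrobenzoic acid, OC(=O)c1ccc(cc1)[N+](=O)[O-]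
Why: Mitsunobu reaction, in which the secondary allylic C5–OH is activated as its oxyphosphonium ion and displaced by 4-nitrobenzoate in an SN2 step with inversion, sets the 5S centre (oxygen now cis to C1–OH) while the tertiary C1–OH cannot be activated.

Step 6
Reactants: 6 prop-2-en-1-yl (1S,5S)-1-hydroxy-5-[(4-nitrobenzoyl)oxy]cyclohex-3-ene-1-carboxylate
Product: 7 prop-2-en-1-yl (1S,5S)-1,5-dihydroxycyclohex-3-ene-1-carboxylate (cis-diol)
Conditions: K2CO3 (0.2 equiv), allyl alcohol, 0 °C
Reagents that add atoms: none
Why: Base-catalysed transesterification removes the electron-poor aroyl group by acyl–oxygen cleavage, so C5 keeps its configuration, and running it in allyl alcohol makes any exchange at the hindered C1 ester degenerate.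

Step 7
Reactants: 7 prop-2-en-1-yl (1S,5S)-1,5-dihydroxycyclohex-3-ene-1-carboxylate
Product: 8 prop-2-en-1-yl (1S,5S)-3,3-di(propan-2-yl)-2,4-dioxa-3-silabicyclo[3.3.1]non-6-ene-1-carboxylate
Conditions: i-Pr2Si(OTf)2, 2,6-lutidine, CH2Cl2, 0 °C to rt
Reagents that add atoms: di(propan-2-yl)silyl bis(trifluoromethanesulfonate), CC(C)[Si](OS(=O)(=O)C(F)(F)F)(OS(=O)(=O)C(F)(F)F)C(C)C
Why: Silylene protection of a 1,3-diol with a dialkylsilyl bis(triflate) bridges the cis-diaxial O1 and O5 through one silicon atom, which makes C1 a bridgehead of a 2,4-dioxa-3-silabicyclo[3.3.1]non-6-ene and protects both hydroxyls at once.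

Step 8
Reactants: 8 prop-2-en-1-yl (1S,5S)-3,3-di(propan-2-yl)-2,4-dioxa-3-silabicyclo[3.3.1]non-6-ene-1-carboxylate
Product: 9 (1S,5S)-3,3-di(propan-2-yl)-2,4-dioxa-3-silabicyclo[3.3.1]non-6-ene-1-carboxylic acid
Conditions: Pd(PPh3)4 (5 mol%), morpholine, THF, rt; pH 5 work-up
Reagents that add atoms: none
Why: Tsuji–Trost deallylation, in which zerovalent palladium ionises the allyl ester at its allyl carbon and morpholine captures the π-allyl unit, frees the hindered bridgehead acid under neutral conditions because the ring C5–O silyl ether is no leaving group.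

Step 9
Reactants: 9 (1S,5S)-3,3-di(propan-2-yl)-2,4-dioxa-3-silabicyclo[3.3.1]non-6-ene-1-carboxylic acid
Product: 10 1,3-dioxoisoindolin-2-yl (1S,5S)-3,3-di(propan-2-yl)-2,4-dioxa-3-silabicyclo[3.3.1]non-6-ene-1-carboxylate
Conditions: N-hydroxyphthalimide, DIC, DMAP (cat.), CH2Cl2, rt
Reagents that add atoms: N-hydroxyphthalimide, O=C1N(O)C(=O)c2ccccc12
Why: Carbodiimide-mediated (Steglich-type) esterification of the acid with N-hydroxyphthalimide gives the redox-active N-acyloxyphthalimide without touching the silylene or the ring alkene.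

Step 10
Reactants: 11 5-phenylpent-1-yne; 12 12-bromododecanoic acid
Product: 15 17-phenylheptadec-13-ynoic acid, via lithium 5-phenylpent-1-yn-1-ide 13 (not isolated), via lithium 12-bromododecanoate 14 (not isolated)
Conditions: 11 (2.2 equiv), n-BuLi (2.1 equiv), THF/DMPU, −78 to 0 °C; then 12, 0 °C to rt; aq. HCl
Reagents that add atoms: none
Why: SN2 alkylation of a lithium acetylide by a primary alkyl bromide, with the acid carried as its lithium carboxylate, forms the C12–C13 bond of the chain acid and places the triple bond where the Z alkene is needed.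

Step 11
Reactants: 15 17-phenylheptadec-13-ynoic acid
Product: 16 (13Z)-17-phenylheptadec-13-enoic acid
Conditions: H2 (1 atm), Pd/CaCO3 poisoned with Pb(OAc)2, quinoline, EtOAc, rt
Reagents that add atoms: none
Why: Alkyne semi-hydrogenation of the Lindlar type adds H2 syn on the lead-poisoned palladium surface and stops at the alkene, which gives the 13Z geometry and leaves the arene and the acid alone.

Step 12
Reactants: 16 (13Z)-17-phenylheptadec-13-enoic acid
Product: 17 1,3-dioxoisoindolin-2-yl (13Z)-17-phenylheptadec-13-enoate
Conditions: N-hydroxyphthalimide, DIC, DMAP (cat.), CH2Cl2, rt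
Reagents that add atoms: N-hydroxyphthalimide, O=C1N(O)C(=O)c2ccccc12
Why: Carbodiimide-mediated (Steglich-type) esterification with N-hydroxyphthalimide converts the chain acid into its redox-active ester.

Step 13
Reactants: 10 1,3-dioxoisoindolin-2-yl (1S,5S)-3,3-di(propan-2-yl)-2,4-dioxa-3-silabicyclo[3.3.1]non-6-ene-1-carboxylate; 17 1,3-dioxoisoindolin-2-yl (13Z)-17-phenylheptadec-13-enoate
Product: 18 (1S,5S)-1-[(12Z)-16-phenylhexadec-12-en-1-yl]-3,3-di(propan-2-yl)-2,4-dioxa-3-silabicyclo[3.3.1]non-6-ene
Conditions: 10 (1 equiv), 17 (3 equiv), NiCl2·6H2O (20 mol%), 2,2':6',2''-terpyridine (20 mol%), AgNO3 (0.3 equiv), Mg anode, reticulated vitreous carbon cathode, NMP, constant current, rt, undivided cell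
Reagents that add atoms: none
Why: Proposed new method: monovalent nickel–terpyridine species formed at the cathode transfer one electron to each N-acyloxyphthalimide, which fragments to phthalimide anion, CO2 and a carbon radical; the primary radical from 17 is captured by nickel, the bridgehead C1 radical from 10 adds to the resulting alkylnickel species, and reductive elimination from dialkyl trivalent nickel forms the C1–C1' bond. The closest known reaction type is the nickel-electrocatalytic doubly decarboxylative C(sp3)–C(sp3) coupling of two redox-active esters, established for primary and secondary acids including α-alkoxy ones, and, for the bridgehead partner, the nickel-catalysed decarboxylative alkylation of redox-active esters with dialkylzinc reagents; what is new is a fully substituted, oxygen-bearing bridgehead carbon as one partner. No ring is closed. C1 is re-formed with retention: held in the silylene cage it is a pyramidal bridgehead radical whose only free lobe is the exo one vacated by CO2, so the chain ends up trans to the C5 oxygen and the two oxygens stay cis. The step needs cross- over homo-coupling and intact ring and Z alkenes: the bridgehead radical does not dimerise and cannot undergo β-hydride elimination on nickel (Bredt), the excess of 17 keeps the alkylnickel pool primary, and the homocoupled chain is an apolar hydrocarbon. The Si–O tether is chosen because, unlike an acetal, it offers the C1 radical no β-scission to a ketone and, unlike a carbonate, it gives low-valent nickel no allylic leaving group at C5.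

Step 14
Reactants: 18 (1S,5S)-1-[(12Z)-16-phenylhexadec-12-en-1-yl]-3,3-di(propan-2-yl)-2,4-dioxa-3-silabicyclo[3.3.1]non-6-ene
Product: 19 (1S,5S)-1-[(12Z)-16-phenylhexadec-12-en-1-yl]cyclohex-3-ene-1,5-diol
Conditions: HF·pyridine, THF/pyridine, 0 °C to rt
Reagents that add atoms: none
Why: Fluoride-driven cleavage of the silylene, pulled by Si–F bond formation, breaks only Si–O bonds, so both carbinol carbons keep their configuration and the allylic C5–O bond is never ionised.

**Compound list**

1 | (−)-quinic acid, (1S,3R,4S,5R)-1,3,4,5-tetrahydroxycyclohexane-1-carboxylic acid | OC(=O)[C@]1(O)C[C@@H](O)[C@@H](O)[C@H](O)C1 | starting material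
2 | quinide, (1S,3R,4R,5R)-1,3,4-trihydroxy-6-oxabicyclo[3.2.1]octan-7-one | O=C1O[C@@H]2C[C@@]1(O)C[C@@H](O)[C@H]2O | intermediate
3 | 3,4-O-thiocarbonylquinide (cis-fused cyclic thionocarbonate of the C3/C4 diol of 2, C1–OH free) | O=C1O[C@@H]2C[C@@]1(O)C[C@H]3OC(=S)O[C@@H]23 | intermediate
4 | (1S,5R)-1-hydroxy-6-oxabicyclo[3.2.1]oct-3-en-7-one | O=C1O[C@@H]2C[C@@]1(O)CC=C2 | intermediate
5 | prop-2-en-1-yl (1S,5R)-1,5-dihydroxycyclohex-3-ene-1-carboxylate (trans-diol) | C=CCOC(=O)[C@]1(O)CC=C[C@H](O)C1 | intermediate
6 | prop-2-en-1-yl (1S,5S)-1-hydroxy-5-[(4-nitrobenzoyl)oxy]cyclohex-3-ene-1-carboxylate | C=CCOC(=O)[C@]1(O)CC=C[C@@H](OC(=O)c2ccc(cc2)[N+](=O)[O-])C1 | intermediate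
7 | prop-2-en-1-yl (1S,5S)-1,5-dihydroxycyclohex-3-ene-1-carboxylate (cis-diol) | C=CCOC(=O)[C@]1(O)CC=C[C@@H](O)C1 | intermediate
8 | prop-2-en-1-yl (1S,5S)-3,3-di(propan-2-yl)-2,4-dioxa-3-silabicyclo[3.3.1]non-6-ene-1-carboxylate | C=CCOC(=O)[C@]12CC=C[C@H](C1)O[Si](C(C)C)(C(C)C)O2 | intermediate
9 | (1S,5S)-3,3-di(propan-2-yl)-2,4-dioxa-3-silabicyclo[3.3.1]non-6-ene-1-carboxylic acid | OC(=O)[C@]12CC=C[C@H](C1)O[Si](C(C)C)(C(C)C)O2 | intermediate
10 | 1,3-dioxoisoindolin-2-yl (1S,5S)-3,3-di(propan-2-yl)-2,4-dioxa-3-silabicyclo[3.3.1]non-6-ene-1-carboxylate | O=C(ON1C(=O)c2ccccc2C1=O)[C@]12CC=C[C@H](C1)O[Si](C(C)C)(C(C)C)O2 | intermediate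
11 | 5-phenylpent-1-yne | C#CCCCc1ccccc1 | starting material
12 | 12-bromododecanoic acid | OC(=O)CCCCCCCCCCCBr | starting material
13 | lithium 5-phenylpent-1-yn-1-ide | [Li]C#CCCCc1ccccc1 | intermediate (not isolated)
14 | lithium 12-bromododecanoate | [Li+].[O-]C(=O)CCCCCCCCCCCBr | intermediate (not isolated)
15 | 17-phenylheptadec-13-ynoic acid | OC(=O)CCCCCCCCCCCC#CCCCc1ccccc1 | intermediate
16 | (13Z)-17-phenylheptadec-13-enoic acid | OC(=O)CCCCCCCCCCC/C=C\CCCc1ccccc1 | intermediate
17 | 1,3-dioxoisoindolin-2-yl (13Z)-17-phenylheptadec-13-enoate | O=C(ON1C(=O)c2ccccc2C1=O)CCCCCCCCCCC/C=C\CCCc1ccccc1 | intermediate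
18 | (1S,5S)-1-[(12Z)-16-phenylhexadec-12-en-1-yl]-3,3-di(propan-2-yl)-2,4-dioxa-3-silabicyclo[3.3.1]non-6-ene | c1ccccc1CCC/C=C\CCCCCCCCCCC[C@]12CC=C[C@H](C1)O[Si](C(C)C)(C(C)C)O2 | intermediate
19 | (1S,5S)-1-[(12Z)-16-phenylhexadec-12-en-1-yl]cyclohex-3-ene-1,5-diol | O[C@@H]1C=CC[C@@](O)(CCCCCCCCCCC/C=C\CCCc2ccccc2)C1 | target

**Count and risks**

Total step count: 14. Longest linear sequence: 11 steps (steps 1–9, 13 and 14, from (−)-quinic acid).

Steps most likely to fail:

1. Step 13 (the proposed new method). Radical sorting may fail: the bridgehead radical may be reduced or pick up a hydrogen atom before it meets the primary alkylnickel species (protodecarboxylation), while the primary radicals couple with each other. The fallback uses known chemistry, the nickel-catalysed decarboxylative alkyl–alkyl coupling of a redox-active ester with a dialkylzinc, a reaction type that accepts bridgehead esters. It sets out from 10, with the chain partner rebuilt from acetylide 13, and comes back to the route at 18. Acetylide 13 is alkylated with an excess of commercial 1,11-dibromoundecane (THF/DMPU) to (16-bromohexadec-4-yn-1-yl)benzene F1. Semi-hydrogenation as in step 11 should give [(4Z)-16-bromohexadec-4-en-1-yl]benzene F2. Mg turnings in THF convert it into bromo[(12Z)-16-phenylhexadec-12-en-1-yl]magnesium F3, and ZnCl2 (0.5 equiv) into bis[(12Z)-16-phenylhexadec-12-en-1-yl]zinc F4. F4 (2 equiv) and 10 with NiCl2·dme (20 mol%) and 4,4'-di-tert-butyl-2,2'-bipyridine (40 mol%) in THF/DMF at rt should give 18, the cage again enforcing retention at C1.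

2. Step 5. Allylic transposition may accompany the displacement (SN2' attack at C3). In this pseudo-symmetric ring the anti mode of that pathway delivers the mirror-image ester, so enantiopurity would erode and go unnoticed without a chiral assay; elimination of the activated oxygen to a diene is a second loss channel. The fallback resets the centre through the ketone; it sets out from 5 and comes back at 7, so 6 and step 6 are skipped. MnO2 (CH2Cl2, rt) oxidises the allylic alcohol to prop-2-en-1-yl (1S)-1-hydroxy-5-oxocyclohex-3-ene-1-carboxylate F5, which is kept cold and free of base because it can aromatise by β-elimination. A reagent-controlled Corey–Bakshi–Shibata reduction follows, with (R)-Me-CBS oxazaborolidine [(3aR)-1-methyl-3,3-diphenyltetrahydro-1H,3H-pyrrolo[1,2-c][1,3,2]oxazaborole, 20 mol%] and catecholborane in toluene at −60 °C. With the alkene arm as the large group, the catalyst should deliver hydride 1,2 to the face that gives the 5S carbinol 7.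

3. Step 7. Ring closure onto the hindered tertiary C1–OH may stall after silylation of O5, or the bis(triflate) may bridge two molecules instead of two oxygens of one. The fallback builds the bridge in two separate Si–O bond-forming events; it sets out from 7 and comes back at 8. Chlorodi(propan-2-yl)silane (i-Pr2SiHCl) and imidazole in CH2Cl2 at −20 °C silylate only the secondary C5–OH, giving prop-2-en-1-yl (1S,5S)-5-{[di(propan-2-yl)silyl]oxy}-1-hydroxycyclohex-3-ene-1-carboxylate F6. KOt-Bu (10 mol%) in THF at 0 °C to rt then closes the ring by base-catalysed dehydrogenative coupling of the Si–H with the tertiary hydroxyl, with loss of H2, to give 8.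

**Further compounds**

F1 | step 13 | (16-bromohexadec-4-yn-1-yl)benzene | BrCCCCCCCCCCCC#CCCCc1ccccc1
F2 | step 13 | [(4Z)-16-bromohexadec-4-en-1-yl]benzene | BrCCCCCCCCCCC/C=C\CCCc1ccccc1
F3 | step 13 | bromo[(12Z)-16-phenylhexadec-12-en-1-yl]magnesium | Br[Mg]CCCCCCCCCCC/C=C\CCCc1ccccc1
F4 | step 13 | bis[(12Z)-16-phenylhexadec-12-en-1-yl]zinc | c1ccccc1CCC/C=C\CCCCCCCCCCC[Zn]CCCCCCCCCCC/C=C\CCCc1ccccc1
F5 | step 5 | prop-2-en-1-yl (1S)-1-hydroxy-5-oxocyclohex-3-ene-1-carboxylate | C=CCOC(=O)[C@]1(O)CC=CC(=O)C1
F6 | step 7 | prop-2-en-1-yl (1S,5S)-5-{[di(propan-2-yl)silyl]oxy}-1-hydroxycyclohex-3-ene-1-carboxylate | C=CCOC(=O)[C@]1(O)CC=C[C@@H](O[SiH](C(C)C)C(C)C)C1
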